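The numbers in the tables come from a simulation for substances that don't exist; the scatter is artificial.

Links were the product I wanted, so I followed one first end group to its fork: it becomes a link or a ring.

| setting | Thursday's | Friday's | Wednesday's | teal | violet | red | amber |
|---|---|---|---|---|---|---|---|
| first end groups | 1 mM | 1.4 mM | 2.2 mM | 1.0 mM (fed, over 2.5 min) | 1.0 mM (fed, over 2.5 min) | 1.0 mM (in portions, 2, over 2.5 min) | 1.0 mM |
| second end groups | 0.90 mM | 0.90 mM | 0.90 mM | 0.900 mM | 0.900 mM | 0.900 mM | 0.900 mM (fed, over 2.5 min) |
| temperature | 85 °C | 100 °C | 85 °C | 100 °C |  | 100 °C | 100 °C |
| remark | run made earlier | run made earlier | run made earlier | all else is in the flask from the start; the feed brings no volume worth counting | the addition at 70 °C, then warmed to 100 °C; the feed brings no volume worth counting | first portion at the start, last at 2.5 min | all else is in the flask from the start; the feed brings no volume worth counting |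
| time |  |  |  | 3.0 min | 3.0 min | 3.0 min | 3.0 min |

| run | time / min | links / % | rings / % |
|---|---|---|---|
| Thursday's | 0.500 | 27.8 | 61.8 |
| Thursday's | 1.33 | 28.8 | 60.6 |
| Thursday's | 3.00 | 28.4 | 61.1 |
| Thursday's | 4.00 | 27.1 | 59.7 |
| Friday's | 0.200 | 12.7 | 48.5 |
| Friday's | 0.417 | 14.2 | 49.1 |
| Friday's | 1.00 | 11.2 | 50.3 |
| Friday's | 2.50 | 13.5 | 50.5 |
| Wednesday's | 0.667 | 10.7 | 27.5 |
| Wednesday's | 2.00 | 12.9 | 26.6 |
| Wednesday's | 3.00 | 11.8 | 28.2 |
| Wednesday's | 5.00 | 11.6 | 27.0 |

(scatter of a reading: 1 percentage point)

- amounts and yields of links count idle adduct too
- steps thought possible: second end groups -> decomposed reagent; first end groups + second end groups -> links; first end groups + second end groups -> rings; second end groups + links <-> idle adduct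

- the flask that comes out highest in share of links in links plus rings, or "all alike" when all lie within 1.5 percentage points (teal / violet / red / amber / all alike)
- share of links in links plus rings at the end, teal
- share of links in links plus rings at the end, violet
- share of links in links plus rings at the end, red
- share of links in links plus rings at the end, amber

1. Friday's readings put, on average, 0.875 mM into links and rings out of 0.90 mM of second end groups, nearly all of the limiting reagent. So I compared two rates, link formation and ring formation.

2. Their ratio, links over rings, is the fork ratio (a selectivity factor). Friday's readings gave 0.260.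

3. Wednesday's run, with about twice the first end groups of Thursday's and at the same 85 °C, read 0.430, and Thursday's read 0.461. I therefore put teal and red, both at 100 °C with second end groups in the flask from the start as in Friday's run, at Friday's share, 20.6%.

4. Thursday's ratio, at 85 °C, exceeded Friday's, at 100 °C, so I put violet, added at 70 °C, above Thursday's share of 31.6%.

5. Thursday's, Friday's and Wednesday's runs were charged with 0.90 mM, 0.90 mM and 0.90 mM of second end groups, so their readings gave no test of how the fork ratio follows that charge. I supposed that link rate follows second end groups and ring rate does not. Friday's readings stood level from 0.200 min, well inside the 2.5 min feed, so in amber I estimated second end groups at 8.00% of the charge, the feed of that interval. That put amber near 2.04%, and violet highest.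

6. The forecast gave teal 20.6%, violet 44%, red 20.6% and amber 20.6%, holding that “feed mode should not matter”.

7. The flasks gave teal 18.4%, violet 40.8%, red 27.9% and amber 0.00715%, with violet highest.

    second end groups → decomposed reagent (k = 0.0170 /s, Ea = 102 kJ/mol)
    first end groups + second end groups → links (k = 170 /M/s, Ea = 38.0 kJ/mol)
    first end groups + second end groups → rings, rate k3*[first end groups] as long as [second end groups] is above zero (k = 0.230 /s, Ea = 80.0 kJ/mol)
    second end groups + links ⇌ idle adduct, settled at all times (K = 890 /M, ΔH = −32.0 kJ/mol)
    (constants at 100 °C)

8. In amber at 1.25 min, a first end group had a half-life of 1.1 min by the ring step and 250 h by the link step, so amber's fork ratio at that moment was 6.98 × 10⁻⁵, far below the 0.260 read from Friday's run. A repeat of amber at 85 °C gave 0.0154%, which is 2.15 times amber's share, while Thursday's fork ratio was 1.77 times Friday's.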